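## Retrosynthetic overview

1. Target ⇒ remove three MOM acetals and convert the C4 dithioketal to C=O ⇒ a spiro-dithiane flavan that already holds rings A, B, C and the pyran ring D.
2. Ring C is cut at two bonds at once, C3–C4 and O1–C8a. The ring A formyl carbon acts as an acyl anion (a 2-lithio-2-aryl-1,3-dithiane with an ortho C–F). It attacks the CH2 of a ring B aryl oxirane, and the released alkoxide then displaces fluoride. The C2–O bond is never broken.
3. (R)-Oxirane ⇒ α-chloroketone by asymmetric transfer hydrogenation. This is the only step that sets stereochemistry.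
4. Ring B ketone ⇒ 5-bromoresacetophenone + prenal (chromenylation, ring D), then Stille prenylation. Ring A dithiane ⇒ 5-fluororesorcinol + 1,3-dithiane.
5. Ring order: D first, then the temporary oxirane and dithiane, then ring C last.

Assumption: 5-bromoresacetophenone, prenal, tributyl(prenyl)stannane, 5-fluororesorcinol and 1,3-dithiane are bought as catalogue chemicals, and atoms carry flavanone numbering.
Abbreviation: ArB = 5-(methoxymethoxy)-2,2-dimethyl-8-(3-methylbut-2-en-1-yl)-2H-chromen-6-yl.

## Route

Step 1
Reactants: 1 1-(5-bromo-2,4-dihydroxyphenyl)ethan-1-one; 2 3-methylbut-2-enal (prenal)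
Product: 4 1-(8-bromo-5-hydroxy-2,2-dimethyl-2H-chromen-6-yl)ethan-1-one, via ortho-quinone methide 3 (not isolated)
Conditions: ethylenediammonium diacetate (20 mol %), toluene, reflux, Dean–Stark
Reagents that add atoms: none
Why: Formal [3+3] chromenylation, in which the only free nucleophilic ring carbon (between the two OH groups, the other site being blocked by Br) attacks prenal in a Knoevenagel-type step, water is lost to give 3, and an oxa-6π electrocyclisation closes through the oxygen para to the acetyl group because the other OH is held in a hydrogen bond to C=O.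

Step 2
Reactants: 4 1-(8-bromo-5-hydroxy-2,2-dimethyl-2H-chromen-6-yl)ethan-1-one
Product: 5 1-[8-bromo-5-(methoxymethoxy)-2,2-dimethyl-2H-chromen-6-yl]ethan-1-one
Conditions: MOMCl, K2CO3, DMF, 0 to 40 °C
Reagents that add atoms: chloromethyl methyl ether (MOMCl), COCCl
Why: Williamson-type O-alkylation by a very reactive α-chloro ether, with carbonate in DMF strong enough to break the chelate but too weak to enolise the methyl ketone.

Step 3
Reactants: 5 1-[8-bromo-5-(methoxymethoxy)-2,2-dimethyl-2H-chromen-6-yl]ethan-1-one; 6 tributyl(3-methylbut-2-en-1-yl)stannane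
Product: 7 1-ArB-ethan-1-one (methyl ketone of ring B)
Conditions: Pd(PPh3)4 (5 mol %), DMF, 100 °C
Reagents that add atoms: none
Why: Stille coupling, in which zerovalent palladium inserts into the aryl C–Br bond, tin transfers the prenyl group, and reductive elimination from the η3-prenyl complex occurs at the unsubstituted terminus to give the linear prenyl arene, while the ketone, MOM acetal and chromene alkene stay inert.

Step 4
Reactants: 7 1-ArB-ethan-1-one
Product: 9 2-chloro-1-ArB-ethan-1-one, via lithium enolate 8 (not isolated)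
Conditions: LiN(SiMe3)2, THF, −78 °C; TsCl, −78 to 0 °C
Reagents that add atoms: p-toluenesulfonyl chloride (TsCl), Cc1ccc(cc1)S(=O)(=O)Cl
Why: Electrophilic α-chlorination of a preformed enolate, in which the methyl group is the only enolisable site and 8 takes positive chlorine from TsCl (sulfinate leaves) at a temperature where both alkenes and the arene ignore this weak chlorine donor.

Step 5
Reactants: 9 2-chloro-1-ArB-ethan-1-one
Product: 11 (2R)-2-ArB-oxirane, via (R)-chlorohydrin 10 (not isolated)
Conditions: Cp*RhCl[(S,S)-TsDPEN] (0.5 mol %), HCO2H–Et3N (1:1), THF, 25 °C; then 2 M aq NaOH, 0 °C to rt; used crude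
Reagents that add atoms: none
Why: Noyori–Ikariya asymmetric transfer hydrogenation then intramolecular Williamson closure, in which outer-sphere Rh–H/N–H transfer reduces only the polar C=O and the (S,S)-ligand exposes the face that gives (R)-10 (the sense known for 2-chloroacetophenones), after which NaOH closes the ring by 3-exo-tet displacement at CH2 without touching the stereocentre, so 11 is (R).

Step 6
Reactants: 12 5-fluorobenzene-1,3-diol; 13 1,3-dithiane
Product: 15 4-(1,3-dithian-2-yl)-5-fluorobenzene-1,3-diol, via 2-chloro-1,3-dithiane 14 (not isolated)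
Conditions: 13, N-chlorosuccinimide, CH2Cl2, 0 °C to rt, 30 min; then 12 in Et2O, 0 °C to rt
Reagents that add atoms: none
Why: Electrophilic aromatic substitution (a masked formylation), in which 14 ionises to the sulfur-stabilised 1,3-dithian-2-ylium ion and this attacks the resorcinol para to one OH, ortho to the other and next to F, the site where 5-substituted resorcinols are formylated, because the position between the two OH groups is too crowded for the bulky cation.

Step 7
Reactants: 15 4-(1,3-dithian-2-yl)-5-fluorobenzene-1,3-diol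
Product: 16 2-[2-fluoro-4,6-bis(methoxymethoxy)phenyl]-1,3-dithiane
Conditions: MOMCl (2.4 equiv), K2CO3, acetone, 0 °C to rt
Reagents that add atoms: chloromethyl methyl ether (MOMCl), COCCl
Why: Double Williamson-type O-alkylation of two unchelated phenols, with the thioacetal C–H not acidic to carbonate and sulfur a far poorer nucleophile than phenoxide.

Step 8
Reactants: 16 2-[2-fluoro-4,6-bis(methoxymethoxy)phenyl]-1,3-dithiane; 11 (2R)-2-ArB-oxirane
Product: 19 (2S)-2-ArB-5,7-bis(methoxymethoxy)-2,3-dihydrospiro[chromene-4,2'-[1,3]dithiane], via lithiated dithiane 17 (not isolated), via lithium alkoxide 18 (not isolated)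
Conditions: 16, n-BuLi (1.05 equiv), THF, −78 to −30 °C; 11, −78 °C to rt; then KOt-Bu (20 mol %), DMPU, 60 °C
Reagents that add atoms: none
Why: Proposed new method: Corey–Seebach umpolung merged with ring closure in one flask; carbanion 17 (the ring A formyl carbon as an acyl anion) opens oxirane 11 by SN2 at the unhindered CH2, joining two carbons that are both electrophilic in their parent forms and leaving the C2–O bond untouched, and alkoxide 18 then sits in a six-ring relation to a C–F carbon whose Meisenheimer charge falls on carbons flanked by the two meta acetal oxygens, so that after catalytic Li/K exchange in DMPU (precipitating LiF returns KF to potassium alkoxide) and with Thorpe–Ingold help from the dithiane it should close O1–C8a by intramolecular SNAr to give (2S)-19 with retention; the closest known reaction types are the opening of styrene oxides by 2-aryl-2-lithio-1,3-dithianes, the alkoxide cyclisation of 3-(2-fluoroaryl)propanols to chromans and the SNAr of 1-fluoro-3,5-dialkoxybenzenes with potassium nucleophiles.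

Step 9
Reactants: 19 (2S)-spiro-dithiane flavan
Product: 20 (2S)-2-ArB-5,7-bis(methoxymethoxy)-2,3-dihydro-4H-chromen-4-one
Conditions: MeI (10 equiv), CaCO3, MeCN–H2O 9:1, 45 °C
Reagents that add atoms: water, O
Why: Alkylative dithioketal hydrolysis, in which S-methylation makes sulfur a leaving group, the thionium ion is stabilised by the ring A oxygen donors and trapped by water, CaCO3 keeps the medium neutral so that the MOM acetals and the labile C2 centre (retro-oxa-Michael) survive, and MeI ignores the alkenes that oxidative or mercury-based methods would attack.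

Step 10
Reactants: 20 (2S)-tris-MOM flavanone
Product: 21 (2S)-5,7-dihydroxy-2-[5-hydroxy-2,2-dimethyl-8-(3-methylbut-2-en-1-yl)-2H-chromen-6-yl]-2,3-dihydro-4H-chromen-4-one
Conditions: HCl (1.25 M in MeOH), 25 to 40 °C, monitored by chiral HPLC
Reagents that add atoms: none
Why: Acid-catalysed transacetalisation of three aryl MOM acetals to methanol, in which no free OH lies ortho to the prenyl group (so acid-induced chroman formation is impossible) and the low temperature keeps C2–O1 ionisation, the racemisation path of this electron-rich flavanone, slow.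

## Compound list

1 | 1-(5-bromo-2,4-dihydroxyphenyl)ethan-1-one | CC(=O)c1cc(Br)c(O)cc1O | starting material
2 | 3-methylbut-2-enal | CC(C)=CC=O | starting material
3 | 4-acetyl-6-bromo-3-hydroxy-2-(3-methylbut-2-en-1-ylidene)cyclohexa-3,5-dien-1-one | CC(=O)C1=C(O)C(=CC=C(C)C)C(=O)C(Br)=C1 | intermediate
4 | 1-(8-bromo-5-hydroxy-2,2-dimethyl-2H-chromen-6-yl)ethan-1-one | CC(=O)c1cc(Br)c2OC(C)(C)C=Cc2c1O | intermediate
5 | 1-[8-bromo-5-(methoxymethoxy)-2,2-dimethyl-2H-chromen-6-yl]ethan-1-one | CC(=O)c1cc(Br)c2OC(C)(C)C=Cc2c1OCOC | intermediate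
6 | tributyl(3-methylbut-2-en-1-yl)stannane | CCCC[Sn](CCCC)(CCCC)CC=C(C)C | starting material
7 | 1-[5-(methoxymethoxy)-2,2-dimethyl-8-(3-methylbut-2-en-1-yl)-2H-chromen-6-yl]ethan-1-one | CC(=O)c1cc(CC=C(C)C)c2OC(C)(C)C=Cc2c1OCOC | intermediate
8 | lithium 1-[5-(methoxymethoxy)-2,2-dimethyl-8-(3-methylbut-2-en-1-yl)-2H-chromen-6-yl]ethen-1-olate | [Li]OC(=C)c1cc(CC=C(C)C)c2OC(C)(C)C=Cc2c1OCOC | intermediate
9 | 2-chloro-1-[5-(methoxymethoxy)-2,2-dimethyl-8-(3-methylbut-2-en-1-yl)-2H-chromen-6-yl]ethan-1-one | ClCC(=O)c1cc(CC=C(C)C)c2OC(C)(C)C=Cc2c1OCOC | intermediate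
10 | (1R)-2-chloro-1-[5-(methoxymethoxy)-2,2-dimethyl-8-(3-methylbut-2-en-1-yl)-2H-chromen-6-yl]ethan-1-ol | ClC[C@H](O)c1cc(CC=C(C)C)c2OC(C)(C)C=Cc2c1OCOC | intermediate
11 | (2R)-2-[5-(methoxymethoxy)-2,2-dimethyl-8-(3-methylbut-2-en-1-yl)-2H-chromen-6-yl]oxirane | C1O[C@@H]1c1cc(CC=C(C)C)c2OC(C)(C)C=Cc2c1OCOC | intermediate
12 | 5-fluorobenzene-1,3-diol | Oc1cc(O)cc(F)c1 | starting material
13 | 1,3-dithiane | C1CSCSC1 | starting material
14 | 2-chloro-1,3-dithiane | ClC1SCCCS1 | intermediate
15 | 4-(1,3-dithian-2-yl)-5-fluorobenzene-1,3-diol | Oc1cc(O)c(C2SCCCS2)c(F)c1 | intermediate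
16 | 2-[2-fluoro-4,6-bis(methoxymethoxy)phenyl]-1,3-dithiane | COCOc1cc(OCOC)c(C2SCCCS2)c(F)c1 | intermediate
17 | 2-[2-fluoro-4,6-bis(methoxymethoxy)phenyl]-2-lithio-1,3-dithiane | [Li]C1(SCCCS1)c1c(F)cc(OCOC)cc1OCOC | intermediate
18 | lithium (1S)-2-{2-[2-fluoro-4,6-bis(methoxymethoxy)phenyl]-1,3-dithian-2-yl}-1-[5-(methoxymethoxy)-2,2-dimethyl-8-(3-methylbut-2-en-1-yl)-2H-chromen-6-yl]ethan-1-olate | [Li]O[C@@H](CC1(SCCCS1)c1c(F)cc(OCOC)cc1OCOC)c1cc(CC=C(C)C)c2OC(C)(C)C=Cc2c1OCOC | intermediate
19 | (2S)-5,7-bis(methoxymethoxy)-2-[5-(methoxymethoxy)-2,2-dimethyl-8-(3-methylbut-2-en-1-yl)-2H-chromen-6-yl]-2,3-dihydrospiro[chromene-4,2'-[1,3]dithiane] | COCOc1cc(OCOC)c2c(c1)O[C@@H](CC21SCCCS1)c1cc(CC=C(C)C)c3OC(C)(C)C=Cc3c1OCOC | intermediate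
20 | (2S)-5,7-bis(methoxymethoxy)-2-[5-(methoxymethoxy)-2,2-dimethyl-8-(3-methylbut-2-en-1-yl)-2H-chromen-6-yl]-2,3-dihydro-4H-chromen-4-one | COCOc1cc(OCOC)c2c(c1)O[C@@H](CC2=O)c1cc(CC=C(C)C)c3OC(C)(C)C=Cc3c1OCOC | intermediate
21 | (2S)-5,7-dihydroxy-2-[5-hydroxy-2,2-dimethyl-8-(3-methylbut-2-en-1-yl)-2H-chromen-6-yl]-2,3-dihydro-4H-chromen-4-one | CC(C)=CCc1cc([C@@H]2CC(=O)c3c(O)cc(O)cc3O2)c(O)c2c1OC(C)(C)C=C2 | target

## Step count and risks

Total steps: 10. Longest linear sequence: 8 (steps 1–5, then 8–10).

**Step 8 (highest risk).** Three things can go wrong. n-BuLi may metalate the ring C–H between F and OMOM instead of the hindered dithiane C–H. Lithium may trigger benzylic opening or rearrangement of the electron-rich oxirane. The fluoride displacement on a ring without an acceptor group may stall.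

The fallback sets out from 16 and 11 and comes back at 19. After the epoxide opening the mixture is quenched with aqueous NH4Cl and the (S)-alcohol F1 is isolated. Ring closure is then changed from addition–elimination to elimination–addition. Lithium 2,2,6,6-tetramethylpiperidide (2.5 equiv, THF, −78 to 0 °C) removes the OH proton and the ring proton flanked by F and OMOM, and LiF is lost. In the 3-alkoxyaryne alkoxide F2 the tethered oxygen can reach only the aryne carbon next to C4a, which is also the electronically preferred distal carbon. The resulting 8-lithio flavan F3 is protonated on work-up to give 19. This turns the competing ring metalation into the productive path.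

**Step 10.** Acid may ionise the C2–O1 bond of the ortho-acyl aryl ether, helped by the very electron-rich ring B, and so erode the ee.

The fallback sets out from 19 and comes back at 21, with the order of the two unmasking events swapped. The MOM groups are removed with HCl in MeOH while C4 is still a dithioketal. In that state O1 belongs to a non-acylated, poorer leaving phenol and no retro-oxa-Michael path exists. This gives the triol spiro-dithiane F5. The ketone is then released last under neutral conditions (MeI, CaCO3, aqueous MeCN, 40 °C), which gives 21 directly.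

**Step 6.** The direct dithianylation of a free fluororesorcinol may give isomer mixtures, double substitution or ring chlorination.

The fallback sets out from 12 and comes back at 15. Vilsmeier–Haack formylation (POCl3, DMF, MeCN, 0 °C to rt, then water) gives 2-fluoro-4,6-dihydroxybenzaldehyde F4. This is thioacetalised with propane-1,3-dithiol (BF3·OEt2, THF–CH2Cl2, 0 °C) to 15, at the cost of one more step.

## Further compounds

F1 | step 8 | (1S)-2-{2-[2-fluoro-4,6-bis(methoxymethoxy)phenyl]-1,3-dithian-2-yl}-1-ArB-ethan-1-ol | O[C@@H](CC1(SCCCS1)c1c(F)cc(OCOC)cc1OCOC)c1cc(CC=C(C)C)c2OC(C)(C)C=Cc2c1OCOC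
F2 | step 8 | lithium (1S)-alkoxide of the 3,5-bis(methoxymethoxy)aryne formed by loss of LiF | [Li]O[C@@H](CC1(SCCCS1)C1=C(OCOC)C=C(OCOC)C#C1)c1cc(CC=C(C)C)c2OC(C)(C)C=Cc2c1OCOC
F3 | step 8 | (2S)-8-lithio derivative of 19 | COCOc1cc(OCOC)c2c(c1[Li])O[C@@H](CC21SCCCS1)c1cc(CC=C(C)C)c3OC(C)(C)C=Cc3c1OCOC
F4 | step 6 | 2-fluoro-4,6-dihydroxybenzaldehyde | O=Cc1c(O)cc(O)cc1F
F5 | step 10 | (2S)-2-[5-hydroxy-2,2-dimethyl-8-(3-methylbut-2-en-1-yl)-2H-chromen-6-yl]-2,3-dihydrospiro[chromene-4,2'-[1,3]dithiane]-5,7-diol | Oc1cc(O)c2c(c1)O[C@@H](CC21SCCCS1)c1cc(CC=C(C)C)c3OC(C)(C)C=Cc3c1O
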